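**Retrosynthetic overview**
- Target ⇐ removal of a benzyl ether, a dioxolane and a TBS ether from a protected (1R,2S) arylglycerol β-aryl ether. The benzylic carbinol C1 is inverted late (Mitsunobu) from the (1S,2S) syn series.
- Key C1–C2 bond: Evans syn aldol of the (Z)-boron enolate of an (aryloxy)acetyl oxazolidinone with O-benzylvanillin. This sets C2 absolutely and C1 relative to it.
- C3 (CH2OH) is the former imide carbonyl, freed by reductive removal of the auxiliary. The aryl–O–CH2 bond comes from Williamson alkylation of acetosyringone with ethyl bromoacetate, with the acetyl group masked as a dioxolane.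
- Rings: no ring of the target is built, since both benzene rings are bought. The only ring formed is the temporary dioxolane (step 2), opened again in step 10.

Assumption: chain numbering is C1 = benzylic carbinol carbon, C2 = aryloxy-bearing carbon, C3 = CH2OH; read this way the target SMILES is the (1R,2S) isomer (erythro, anti in the zigzag drawing).

**Step 1**
Reactants: 1 acetosyringone (1-(4-hydroxy-3,5-dimethoxyphenyl)ethan-1-one); 2 ethyl bromoacetate
Product: 3 ethyl 2-(4-acetyl-2,6-dimethoxyphenoxy)acetate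
Conditions: K2CO3, DMF, 60 °C
Reagents that add atoms: none
Why: Williamson ether synthesis, in which the acidic para-acyl phenoxide of 1 displaces bromide from the very SN2-reactive α-bromo ester while K2CO3 is too weak to enolise the methyl ketone.

**Step 2**
Reactants: 3 ethyl 2-(4-acetyl-2,6-dimethoxyphenoxy)acetate
Product: 4 ethyl 2-[2,6-dimethoxy-4-(2-methyl-1,3-dioxolan-2-yl)phenoxy]acetate
Conditions: TMSOCH2CH2OTMS, TMSOTf (cat.), CH2Cl2, −20 °C → rt; pyridine quench
Reagents that add atoms: 1,2-bis(trimethylsilyloxy)ethane, C[Si](C)(C)OCCO[Si](C)(C)C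
Why: Noyori ketalisation, driven by Si–O–Si bond formation under aprotic conditions so that the ester is not transesterified, masks the ketone that would otherwise be enolised in step 5 and reduced in step 6.

**Step 3**
Reactants: 4 ethyl 2-[2,6-dimethoxy-4-(2-methyl-1,3-dioxolan-2-yl)phenoxy]acetate
Product: 5 2-[2,6-dimethoxy-4-(2-methyl-1,3-dioxolan-2-yl)phenoxy]acetic acid
Conditions: LiOH·H2O, THF/H2O, 0 °C → rt; then cold 1 M HCl to pH 4, immediate extraction
Reagents that add atoms: lithium hydroxide, [Li+].[OH-]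
Why: Ester saponification, in which hydroxide attacks the unhindered aryloxyacetate while the dioxolane is inert to base and survives the brief, cold acidification to pH 4.

**Step 4**
Reactants: 5 2-[2,6-dimethoxy-4-(2-methyl-1,3-dioxolan-2-yl)phenoxy]acetic acid; 6 (R)-4-benzyloxazolidin-2-one
Product: 8 (R)-4-benzyl-3-{2-[2,6-dimethoxy-4-(2-methyl-1,3-dioxolan-2-yl)phenoxy]acetyl}oxazolidin-2-one, via mixed pivalic anhydride 7 (not isolated)
Conditions: t-BuCOCl, Et3N, THF, −20 °C; then LiCl, 6, −20 °C → rt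
Reagents that add atoms: none
Why: N-acylation of the Evans auxiliary through a mixed anhydride, in which the LiCl-activated oxazolidinone attacks the unhindered aryloxyacetyl carbonyl rather than the tert-butyl-shielded one under conditions free of strong acid, the auxiliary stereocentre being bought with 6.

**Step 5**
Reactants: 8 (R)-4-benzyl-3-{2-[2,6-dimethoxy-4-(2-methyl-1,3-dioxolan-2-yl)phenoxy]acetyl}oxazolidin-2-one; 9 4-benzyloxy-3-methoxybenzaldehyde (O-benzylvanillin)
Product: 12 (R)-4-benzyl-3-{(2R,3S)-3-(4-benzyloxy-3-methoxyphenyl)-2-[2,6-dimethoxy-4-(2-methyl-1,3-dioxolan-2-yl)phenoxy]-3-hydroxypropanoyl}oxazolidin-2-one, via (Z)-dibutylboron enolate 10 (not isolated), via dibutylboron aldolate 11 (not isolated)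
Conditions: Bu2BOTf, i-Pr2NEt, CH2Cl2, −78 → 0 °C; 9, −78 → 0 °C; then pH 7 phosphate buffer, MeOH, 30% H2O2, 0 °C
Reagents that add atoms: none
Why: Evans syn aldol, in which the (Z)-boron enolate adds to the aldehyde through a closed Zimmerman–Traxler chair on the enolate face away from the benzyl group of the (R)-auxiliary, setting the acyl chain as 2R,3S (2,3-syn) while the ketal and benzyl ether are untouched.

**Step 6**
Reactants: 12 (R)-4-benzyl-3-{(2R,3S)-3-(4-benzyloxy-3-methoxyphenyl)-2-[2,6-dimethoxy-4-(2-methyl-1,3-dioxolan-2-yl)phenoxy]-3-hydroxypropanoyl}oxazolidin-2-one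
Product: 13 (1S,2S)-1-(4-benzyloxy-3-methoxyphenyl)-2-[2,6-dimethoxy-4-(2-methyl-1,3-dioxolan-2-yl)phenoxy]propane-1,3-diol
Conditions: NaBH4, THF/H2O (4:1), 0 °C → rt
Reagents that add atoms: none
Why: Reductive cleavage of the N-acyl oxazolidinone, in which borohydride reduces the activated exocyclic imide carbonyl to the primary alcohol and releases 6 without touching either stereocentre (the aryloxy carbon changes from R to S only because the CIP priorities change).

**Step 7**
Reactants: 13 (1S,2S)-1-(4-benzyloxy-3-methoxyphenyl)-2-[2,6-dimethoxy-4-(2-methyl-1,3-dioxolan-2-yl)phenoxy]propane-1,3-diol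
Product: 14 (1S,2S)-1-(4-benzyloxy-3-methoxyphenyl)-3-(tert-butyldimethylsilyloxy)-2-[2,6-dimethoxy-4-(2-methyl-1,3-dioxolan-2-yl)phenoxy]propan-1-ol
Conditions: TBSCl (1.05 equiv), imidazole, CH2Cl2, 0 °C
Reagents that add atoms: tert-butyldimethylsilyl chloride, CC(C)(C)[Si](C)(C)Cl
Why: Selective silylation, since the unhindered primary hydroxyl reacts far faster than the secondary benzylic one, which is left free for inversion.

**Step 8**
Reactants: 14 (1S,2S)-1-(4-benzyloxy-3-methoxyphenyl)-3-(tert-butyldimethylsilyloxy)-2-[2,6-dimethoxy-4-(2-methyl-1,3-dioxolan-2-yl)phenoxy]propan-1-ol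
Product: 15 (1R,2S)-1-(4-benzyloxy-3-methoxyphenyl)-3-(tert-butyldimethylsilyloxy)-2-[2,6-dimethoxy-4-(2-methyl-1,3-dioxolan-2-yl)phenoxy]propyl 4-nitrobenzoate
Conditions: 4-O2NC6H4CO2H, PPh3, DIAD, THF, 0 °C → rt
Reagents that add atoms: 4-nitrobenzoic acid, O=C(O)c1ccc(cc1)[N+](=O)[O-]
Why: Mitsunobu reaction, in which the benzylic alkoxyphosphonium ion is displaced by 4-nitrobenzoate in an SN2 step with inversion (C1 goes from S to R, ionisation being disfavoured by the electron-withdrawing β-aryloxy group) while C2 is untouched.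

**Step 9**
Reactants: 15 (1R,2S)-1-(4-benzyloxy-3-methoxyphenyl)-3-(tert-butyldimethylsilyloxy)-2-[2,6-dimethoxy-4-(2-methyl-1,3-dioxolan-2-yl)phenoxy]propyl 4-nitrobenzoate
Product: 16 (1R,2S)-1-(4-benzyloxy-3-methoxyphenyl)-3-(tert-butyldimethylsilyloxy)-2-[2,6-dimethoxy-4-(2-methyl-1,3-dioxolan-2-yl)phenoxy]propan-1-ol
Conditions: K2CO3 (0.2 equiv), MeOH/THF, 0 °C → rt
Reagents that add atoms: none
Why: Transesterification (methanolysis), in which methoxide cleaves the activated 4-nitrobenzoate at the acyl carbon so that the C1–O bond and its configuration are retained, the silyl ether, ketal and benzyl ether being stable to mild base.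

**Step 10**
Reactants: 16 (1R,2S)-1-(4-benzyloxy-3-methoxyphenyl)-3-(tert-butyldimethylsilyloxy)-2-[2,6-dimethoxy-4-(2-methyl-1,3-dioxolan-2-yl)phenoxy]propan-1-ol
Product: 17 (1R,2S)-2-(4-acetyl-2,6-dimethoxyphenoxy)-1-(4-benzyloxy-3-methoxyphenyl)propane-1,3-diol
Conditions: 1 M aq. HCl, THF, 0 °C → rt
Reagents that add atoms: water, O
Why: Acid-catalysed hydrolysis, in which dilute aqueous acid cleaves the primary TBS ether and the aryl-ketone dioxolane (via its oxocarbenium ion) under conditions too mild to ionise the non-phenolic benzylic alcohol or cleave the benzyl ether.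

**Step 11**
Reactants: 17 (1R,2S)-2-(4-acetyl-2,6-dimethoxyphenoxy)-1-(4-benzyloxy-3-methoxyphenyl)propane-1,3-diol
Product: 18 (1R,2S)-2-(4-acetyl-2,6-dimethoxyphenoxy)-1-(4-hydroxy-3-methoxyphenyl)propane-1,3-diol
Conditions: H2 (1 atm), 10% Pd/C, EtOAc, rt, stopped after 1 equiv H2
Reagents that add atoms: none
Why: Hydrogenolysis, in which the aryl benzyl ether is cleaved over Pd/C in a neutral solvent much faster than the electron-rich aryl methyl ketone is reduced or the benzylic C–OH is hydrogenolysed, so both stereocentres are untouched.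

**Compound list**
1 | acetosyringone (1-(4-hydroxy-3,5-dimethoxyphenyl)ethan-1-one) | CC(=O)c1cc(OC)c(O)c(OC)c1 | starting material
2 | ethyl bromoacetate | CCOC(=O)CBr | starting material
3 | ethyl 2-(4-acetyl-2,6-dimethoxyphenoxy)acetate | CCOC(=O)COc1c(OC)cc(C(C)=O)cc1OC | intermediate
4 | ethyl 2-[2,6-dimethoxy-4-(2-methyl-1,3-dioxolan-2-yl)phenoxy]acetate | CCOC(=O)COc1c(OC)cc(C2(C)OCCO2)cc1OC | intermediate
5 | 2-[2,6-dimethoxy-4-(2-methyl-1,3-dioxolan-2-yl)phenoxy]acetic acid | OC(=O)COc1c(OC)cc(C2(C)OCCO2)cc1OC | intermediate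
6 | (R)-4-benzyloxazolidin-2-one | O=C1OC[C@@H](Cc2ccccc2)N1 | starting material
7 | mixed pivalic anhydride of 5 | CC(C)(C)C(=O)OC(=O)COc1c(OC)cc(C2(C)OCCO2)cc1OC | intermediate
8 | (R)-4-benzyl-3-{2-[2,6-dimethoxy-4-(2-methyl-1,3-dioxolan-2-yl)phenoxy]acetyl}oxazolidin-2-one | O=C1OC[C@@H](Cc2ccccc2)N1C(=O)COc1c(OC)cc(C2(C)OCCO2)cc1OC | intermediate
9 | 4-benzyloxy-3-methoxybenzaldehyde | COc1cc(C=O)ccc1OCc1ccccc1 | starting material
10 | (Z)-dibutylboron enolate of 8 | CCCCB(CCCC)O/C(=C\Oc1c(OC)cc(C2(C)OCCO2)cc1OC)N1C(=O)OC[C@H]1Cc1ccccc1 | intermediate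
11 | dibutylboron aldolate of 12 | COc1cc([C@H](OB(CCCC)CCCC)[C@H](C(=O)N2C(=O)OC[C@H]2Cc2ccccc2)Oc2c(OC)cc(C3(C)OCCO3)cc2OC)ccc1OCc1ccccc1 | intermediate
12 | (R)-4-benzyl-3-{(2R,3S)-3-(4-benzyloxy-3-methoxyphenyl)-2-[2,6-dimethoxy-4-(2-methyl-1,3-dioxolan-2-yl)phenoxy]-3-hydroxypropanoyl}oxazolidin-2-one | COc1cc([C@H](O)[C@H](C(=O)N2C(=O)OC[C@H]2Cc2ccccc2)Oc2c(OC)cc(C3(C)OCCO3)cc2OC)ccc1OCc1ccccc1 | intermediate
13 | (1S,2S)-1-(4-benzyloxy-3-methoxyphenyl)-2-[2,6-dimethoxy-4-(2-methyl-1,3-dioxolan-2-yl)phenoxy]propane-1,3-diol | COc1cc([C@H](O)[C@H](CO)Oc2c(OC)cc(C3(C)OCCO3)cc2OC)ccc1OCc1ccccc1 | intermediate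
14 | (1S,2S)-1-(4-benzyloxy-3-methoxyphenyl)-3-(tert-butyldimethylsilyloxy)-2-[2,6-dimethoxy-4-(2-methyl-1,3-dioxolan-2-yl)phenoxy]propan-1-ol | COc1cc([C@H](O)[C@H](CO[Si](C)(C)C(C)(C)C)Oc2c(OC)cc(C3(C)OCCO3)cc2OC)ccc1OCc1ccccc1 | intermediate
15 | (1R,2S)-1-(4-benzyloxy-3-methoxyphenyl)-3-(tert-butyldimethylsilyloxy)-2-[2,6-dimethoxy-4-(2-methyl-1,3-dioxolan-2-yl)phenoxy]propyl 4-nitrobenzoate | COc1cc([C@@H](OC(=O)c2ccc(cc2)[N+](=O)[O-])[C@H](CO[Si](C)(C)C(C)(C)C)Oc2c(OC)cc(C3(C)OCCO3)cc2OC)ccc1OCc1ccccc1 | intermediate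
16 | (1R,2S)-1-(4-benzyloxy-3-methoxyphenyl)-3-(tert-butyldimethylsilyloxy)-2-[2,6-dimethoxy-4-(2-methyl-1,3-dioxolan-2-yl)phenoxy]propan-1-ol | COc1cc([C@@H](O)[C@H](CO[Si](C)(C)C(C)(C)C)Oc2c(OC)cc(C3(C)OCCO3)cc2OC)ccc1OCc1ccccc1 | intermediate
17 | (1R,2S)-2-(4-acetyl-2,6-dimethoxyphenoxy)-1-(4-benzyloxy-3-methoxyphenyl)propane-1,3-diol | COc1cc([C@@H](O)[C@H](CO)Oc2c(OC)cc(C(C)=O)cc2OC)ccc1OCc1ccccc1 | intermediate
18 | (1R,2S)-2-(4-acetyl-2,6-dimethoxyphenoxy)-1-(4-hydroxy-3-methoxyphenyl)propane-1,3-diol | COc1cc([C@@H](O)[C@H](CO)Oc2c(OC)cc(C(C)=O)cc2OC)ccc1O | target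

**Step count**
Total steps: 11. Longest linear sequence: 11 steps (1 → 18); compounds 2, 6 and 9 are bought.

**Steps most likely to fail**

Step 5 (Evans aldol). The boron triflate may open the dioxolane, and the bulky 2,6-dimethoxyphenoxy group may lower the syn selectivity. The fallback sets out from 4 and comes back at 13. Ester 4 is deprotonated with LiN(SiMe3)2 (2.2 equiv, THF, −78 °C) and C-acylated in a crossed Claisen condensation with commercial 4-benzyloxy-3-methoxybenzoyl chloride F1. This gives racemic ethyl 3-(4-benzyloxy-3-methoxyphenyl)-2-[2,6-dimethoxy-4-(2-methyl-1,3-dioxolan-2-yl)phenoxy]-3-oxopropanoate F2, whose C2 epimerises freely. Asymmetric transfer hydrogenation with dynamic kinetic resolution (RuCl(p-cymene)[(R,R)-TsDPEN], HCO2H/Et3N 1:1, CH2Cl2, rt) should then give the syn ester ethyl (2R,3S)-3-(4-benzyloxy-3-methoxyphenyl)-2-[2,6-dimethoxy-4-(2-methyl-1,3-dioxolan-2-yl)phenoxy]-3-hydroxypropanoate F3. LiBH4 (THF, 0 °C) reduces the ester to 13. No boron triflate meets the ketal and both stereocentres come from the catalyst. The (R,R)-ligand is chosen by analogy with aryl ketone reductions, and the sense and syn selectivity for this α-aryloxy substrate are expected rather than established, so they must be confirmed on the product.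

Step 8 (Mitsunobu inversion). The electron-rich benzylic centre may ionise, giving partial retention or elimination. The resulting C1 epimers are diastereomers and separable, and C2 is not at risk. The fallback sets out from 14 and comes back at 16. Compound 14 is oxidised (Dess–Martin periodinane, NaHCO3, CH2Cl2, 0 °C) to (S)-1-(4-benzyloxy-3-methoxyphenyl)-3-(tert-butyldimethylsilyloxy)-2-[2,6-dimethoxy-4-(2-methyl-1,3-dioxolan-2-yl)phenoxy]propan-1-one F4. This is used crude and cold to protect the C2 stereocentre and is reduced at once with Zn(BH4)2 (Et2O, −30 °C). Under chelation control, with zinc bridging the carbonyl oxygen and the C2 aryl ether oxygen and hydride arriving from the side of the small C2–H, the anti alcohol 16 is expected. Chelation by this hindered aryl ether is not assured, so the selectivity may be modest. The other product is 14 itself, which is separated and recycled.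

Step 11 (hydrogenolysis). The acetyl group may be over-reduced or the benzylic C–OH hydrogenolysed. The fallback sets out from 16 and comes back at 18. Compound 16 is hydrogenolysed while the acetyl group is still a dioxolane (H2, Pd/C, EtOAc, rt) to (1R,2S)-3-(tert-butyldimethylsilyloxy)-2-[2,6-dimethoxy-4-(2-methyl-1,3-dioxolan-2-yl)phenoxy]-1-(4-hydroxy-3-methoxyphenyl)propan-1-ol F5. Dilute acid (AcOH/THF/H2O 3:1:1, rt) then removes the silyl ether and the dioxolane to give 18 directly. This trades the reduction risk for brief acid exposure of the phenolic benzylic alcohol.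

**Further compounds**
F1 | step 5 | 4-benzyloxy-3-methoxybenzoyl chloride | COc1cc(C(Cl)=O)ccc1OCc1ccccc1
F2 | step 5 | ethyl 3-(4-benzyloxy-3-methoxyphenyl)-2-[2,6-dimethoxy-4-(2-methyl-1,3-dioxolan-2-yl)phenoxy]-3-oxopropanoate (racemic, C2 labile) | CCOC(=O)C(Oc1c(OC)cc(C2(C)OCCO2)cc1OC)C(=O)c1ccc(OCc2ccccc2)c(OC)c1
F3 | step 5 | ethyl (2R,3S)-3-(4-benzyloxy-3-methoxyphenyl)-2-[2,6-dimethoxy-4-(2-methyl-1,3-dioxolan-2-yl)phenoxy]-3-hydroxypropanoate | COc1cc([C@H](O)[C@H](C(=O)OCC)Oc2c(OC)cc(C3(C)OCCO3)cc2OC)ccc1OCc1ccccc1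
F4 | step 8 | (S)-1-(4-benzyloxy-3-methoxyphenyl)-3-(tert-butyldimethylsilyloxy)-2-[2,6-dimethoxy-4-(2-methyl-1,3-dioxolan-2-yl)phenoxy]propan-1-one | COc1cc(C(=O)[C@H](CO[Si](C)(C)C(C)(C)C)Oc2c(OC)cc(C3(C)OCCO3)cc2OC)ccc1OCc1ccccc1
F5 | step 11 | (1R,2S)-3-(tert-butyldimethylsilyloxy)-2-[2,6-dimethoxy-4-(2-methyl-1,3-dioxolan-2-yl)phenoxy]-1-(4-hydroxy-3-methoxyphenyl)propan-1-ol | COc1cc([C@@H](O)[C@H](CO[Si](C)(C)C(C)(C)C)Oc2c(OC)cc(C3(C)OCCO3)cc2OC)ccc1O
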